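**Plan**

1. Retrosynthesis: first remove the late groups (C11 spiro-epoxide ← ketone/ketal, C6–Cl with C5=C16 ← Δ5 olefin, C14–OAc ← ketone). Then cut C1–C2 and O(C8)–C4 together, then C9–C10 (allylindium + aldehyde), C4–C5 (Stille) and C8–C17 (Reformatsky lactonisation).
2. Enabling feature: the C2/C3/C4 oxygen triad (2,3-diol plus the C4 ether oxygen) lies between quaternary C1 (α to oxygenated C14) and the tertiary C8 oxygen. In the seco form this is a trans-3,4-epoxy aldehyde (1,3-dielectrophile) facing a latent C14 enolate and the C8 hydroxyl (1,5-C,O-dinucleophile). One reductive aldol/transannular epoxide opening therefore closes the ten-membered carbocycle (C1–C10) and the oxane (O, C4–C8).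
3. Forward order: γ-lactone first; the cyclohexane enters as an achiral Baylis–Hillman bromide; ten-membered ring and oxane form together in the key step; the spiro-epoxide comes last.
4. Stereochemistry: C7 from a catalytic asymmetric diazoacetate aldol; C8/C17 relayed from C7 in the lactonisation; C9/C10 from a chelated, anti-selective allylindation; C3/C4 from Sharpless epoxidation (C4 inverted in the key step); C1/C2 in the key step; C14, C6 and C11 by substrate control on the bridged core.

Key step: step 16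

Remark: locants are briarane locants (C1 quaternary C–CH3 with C15 its methyl; C2, C3 diol carbons; C4 oxane CH–O; C5 with C16; C6 CHCl; C7 lactone CH–O; C8 oxygenated quaternary carbon; C9 CH–OAc; C10 ring CH; C11 spiro carbon with C20; C14 ring CH–OAc; C17/C18/C19 lactone CH, its methyl, C=O).
Remark: 1, 4, 6, 12 and 17 are taken as catalogue compounds; 6 is used racemic, so 7 and 8 are epimer mixtures at CHBr, which is erased in step 6.

**Route**

Step 1
Reactants: 1 but-2-yn-1-ol
Product: 2 (Z)-3-iodobut-2-en-1-ol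
Conditions: Red-Al, THF, 0 °C; then I2, −78 °C → rt
Reagents that add atoms: iodine, II
Why: trans-hydroalumination of the propargylic alcohol puts aluminium on C3 cis to the carbinol, and iodinolysis with retention should give the Z iodide (hydroalumination–iodination).

Step 2
Reactants: 2 (Z)-3-iodobut-2-en-1-ol
Product: 3 (Z)-3-iodobut-2-enal
Conditions: MnO2, CH2Cl2, rt, dark
Reagents that add atoms: none
Why: neutral MnO2 oxidation of the allylic alcohol should keep the Z geometry; the enal is used at once.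

Step 3
Reactants: 3 (Z)-3-iodobut-2-enal; 4 ethyl diazoacetate
Product: 5 ethyl (3S,4Z)-2-diazo-3-hydroxy-5-iodohex-4-enoate
Conditions: ProPhenol ligand (5 mol%, enantiomer that gives 3S), Bu2Mg (10 mol%), cis-cyclopentane-1,2-diol (5 mol%), THF, −20 °C
Reagents that add atoms: none
Why: catalytic enantioselective aldol-type 1,2-addition of the diazoacetate to the enal sets C7 under catalyst control (Mg–ProPhenol diazo aldol).

Step 4
Reactants: 5 ethyl (3S,4Z)-2-diazo-3-hydroxy-5-iodohex-4-enoate; 6 2-bromopropanoyl bromide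
Product: 7 ethyl (3S,4Z)-3-[(2-bromopropanoyl)oxy]-2-diazo-5-iodohex-4-enoate (two epimers at CHBr)
Conditions: pyridine, CH2Cl2, −40 → 0 °C
Reagents that add atoms: none
Why: O-acylation of the secondary alcohol installs the C17–C19 unit as a tether on the C7 oxygen; the acceptor diazo ester tolerates the acyl bromide at low temperature.

Step 5
Reactants: 7 diazo ester
Product: 8 ethyl (3S,4Z)-3-[(2-bromopropanoyl)oxy]-5-iodo-2-oxohex-4-enoate
Conditions: DMDO, acetone, −78 → 0 °C
Reagents that add atoms: dimethyldioxirane, CC1(C)OO1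
Why: oxygen transfer to the diazo carbon with loss of N2 gives the α-keto ester under neutral conditions, faster than epoxidation of the electron-poor iodoalkene (diazo-to-carbonyl oxidation); 8 is used crude because C7–H is acidic.

Step 6
Reactants: 8 α-keto ester
Product: 9 ethyl (2S,3S,4R)-3-hydroxy-2-[(Z)-2-iodoprop-1-en-1-yl]-4-methyl-5-oxooxolane-3-carboxylate
Conditions: Zn (activated), THF, 0 °C → rt
Reagents that add atoms: none
Why: intramolecular Reformatsky reaction (5-exo-trig) of the zinc enolate onto the activated ketone closes the γ-lactone; the ester on C8 should go trans to the C7 alkenyl group and the C17 methyl exo, cis to the new hydroxyl, so C7 controls C8 and C17.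

Step 7
Reactants: 9 lactone ester
Product: 10 (3R,4R,5S)-4-hydroxy-4-(hydroxymethyl)-5-[(Z)-2-iodoprop-1-en-1-yl]-3-methyloxolan-2-one
Conditions: NaBH4, EtOH, −20 → 0 °C; AcOH quench
Reagents that add atoms: none
Why: hydroxyl-assisted borohydride reduction should take the α-hydroxy ester selectively while the γ-lactone and the vinyl iodide survive at low temperature.

Step 8
Reactants: 10 diol
Product: 11 (2S,3S,4R)-3-hydroxy-2-[(Z)-2-iodoprop-1-en-1-yl]-4-methyl-5-oxooxolane-3-carbaldehyde
Conditions: SO3·pyridine, DMSO, iPr2NEt, CH2Cl2, 0 °C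
Reagents that add atoms: none
Why: Parikh–Doering oxidation converts the primary hydroxyl of the tertiary/primary diol to the α-hydroxy aldehyde without glycol cleavage; 11 is used at once.

Step 9
Reactants: 12 1,4-dioxaspiro[4.5]dec-6-en-8-one
Product: 13 7-(hydroxymethyl)-1,4-dioxaspiro[4.5]dec-6-en-8-one
Conditions: aq. HCHO, DMAP (cat.), THF/H2O, rt
Reagents that add atoms: formaldehyde, C=O
Why: Morita–Baylis–Hillman hydroxymethylation places C15 on the enone α-carbon (C1).

Step 10
Reactants: 13 allylic alcohol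
Product: 14 7-(bromomethyl)-1,4-dioxaspiro[4.5]dec-6-en-8-one
Conditions: CBr4, PPh3, CH2Cl2, 0 °C
Reagents that add atoms: carbon tetrabromide, BrC(Br)(Br)Br
Why: Appel bromination of the primary allylic alcohol is neutral and spares the ketal.

Step 11
Reactants: 11 lactone aldehyde; 14 bromide
Product: 15 allylation adduct (C9–C10 bond; 9S carbinol, 10S; C8 and C9 hydroxyls free; 1-methylene-14-ketone; C11 ketal; Z vinyl iodide)
Conditions: In powder, THF/H2O (1:1), rt
Reagents that add atoms: none
Why: indium-mediated Barbier allylation; the 2-(metallomethyl)enone should react through its ring γ-carbon (C10) in a chair transition state (ring bond E to CH2In, hence anti C9/C10), with indium chelated by the C8 hydroxyl and the aldehyde and the allyl array on the face away from the C7 alkenyl group; the aldehyde reacts, the ketone does not.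

Step 12
Reactants: 15 diol
Product: 16 C9 acetate of 15
Conditions: Ac2O, pyridine, DMAP (cat.), CH2Cl2, 0 °C
Reagents that add atoms: acetic anhydride, CC(=O)OC(C)=O
Why: the secondary C9 hydroxyl is acetylated selectively over the tertiary C8 hydroxyl, which also blocks hemiketal formation and lactone migration.

Step 13
Reactants: 16 vinyl iodide; 17 (E)-3-(tributylstannyl)prop-2-en-1-ol
Product: 18 (2E,4Z)-dienol (C2H2OH–C3H=C4H–C5(CH3)=C6H–C7)
Conditions: Pd2(dba)3 (cat.), AsPh3, CuI (cat.), DMF, rt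
Reagents that add atoms: none
Why: Stille coupling forms C4–C5 with retention of both alkene geometries and tolerates the enone, the acetate and the free hydroxyls.

Step 14
Reactants: 18 dienol
Product: 19 (3S,4S)-3,4-epoxy alcohol (trans epoxide next to the Z C5=C6 alkene)
Conditions: Ti(OiPr)4, L-(+)-DET, TBHP, 4 Å MS, CH2Cl2, −20 °C
Reagents that add atoms: tert-butyl hydroperoxide, CC(C)(C)OO
Why: Sharpless asymmetric epoxidation acts only on the allylic-alcohol alkene; L-(+)-tartrate sets C3 and C4 by reagent control.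

Step 15
Reactants: 19 epoxy alcohol
Product: 20 epoxy aldehyde (C2 CHO), the seco precursor
Conditions: Dess–Martin periodinane, NaHCO3, CH2Cl2, 0 °C
Reagents that add atoms: none
Why: buffered Dess–Martin oxidation gives the α,β-epoxy aldehyde without opening the vinyl epoxide.

Step 16
Reactants: 20 epoxy aldehyde
Product: 23 bridged core (ten-membered carbocycle, 4,8-ether, 2,3-diol, 14-ketone, C11 ketal), via indium enolate 21 (not isolated), via ten-membered aldolate 22 (not isolated)
Conditions: In(OAc)3 (1.5 equiv), PhSiH3 (1.2 equiv), THF, 0 → 40 °C, 2 mM, slow addition of 20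
Reagents that add atoms: none
Why: Proposed new method: the indium hydride made in situ should add 1,4 to the s-cis exo-methylene enone (C15=C1–C14=O) faster than it reduces the aldehyde, giving the regiodefined tetrasubstituted enolate 21; this closes the ten-membered carbocycle by aldol addition to C2 [10-(enolexo)-exo-trig], and the In(III) aldolate 22, bound to the neighbouring epoxide oxygen, then activates allylic C4 for transannular attack by the C8 hydroxyl [6-exo-tet], which closes the oxane. The closest known reactions are the indium hydride reductive aldol of enones with aldehydes, Reformatsky-type aldol closures of medium rings and the acid-promoted 6-exo cyclisation of hydroxy vinyl epoxides; their combination in one macrocyclising cascade is new. C1 should form by attack on the enolate face anti to the pseudoaxial C9 substituent at C10 (A1,2 strain with the C1 methyl), which gives the trans ring fusion. C2 should follow from the metal chelate between the aldehyde and epoxide oxygens, with attack anti to C4 (2,3-syn); C4 is set by SN2 inversion of the Sharpless epoxide, and C3 is retained. The step needs conjugate hydride delivery in preference to aldehyde reduction (s-cis enone), C1 rather than C13 enolisation (fixed by hydrometalation), ring closure in preference to oligomerisation (high dilution), and aldol before etherification so that a ten- and not an eight-membered ring is closed (the epoxide is activated only once the aldolate is formed).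

Step 17
Reactants: 23 diol ketone
Product: 24 2,3-bis(TBS) ether of 23
Conditions: TBSOTf, 2,6-lutidine, CH2Cl2, −78 → −20 °C
Reagents that add atoms: tert-butyldimethylsilyl triflate, CC(C)(C)[Si](C)(C)OS(=O)(=O)C(F)(F)F
Why: silylation masks the diol so that only the C14 oxygen is acetylated later.

Step 18
Reactants: 24 ketone
Product: 25 14α-alcohol (14S)
Conditions: L-Selectride, THF, −78 °C
Reagents that add atoms: none
Why: the bulky hydride should attack the C14 ketone equatorially and give the axial alcohol cis to C2; lactone, acetate and ketal should survive at −78 °C.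

Step 19
Reactants: 25 alcohol
Product: 26 9,14-diacetate
Conditions: Ac2O, Et3N, DMAP, CH2Cl2, rt
Reagents that add atoms: acetic anhydride, CC(=O)OC(C)=O
Why: DMAP-catalysed acetylation of the only free hydroxyl.

Step 20
Reactants: 26 Δ5 olefin
Product: 27 6α-chloro-5(16)-ene (6S)
Conditions: Ca(OCl)2, CO2 (dry ice), CH2Cl2/H2O, 0 °C
Reagents that add atoms: calcium hypochlorite, [Ca+2].[O-]Cl.[O-]Cl
Why: ene-type allylic chlorination of the only C=C: electrophilic chlorine should add to the less substituted C6 on the face opposite the C3/C9 bridge, with proton loss from the C16 methyl to give the exocyclic methylene.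

Step 21
Reactants: 27 ketal
Product: 28 C11 ketone
Conditions: PPTS, acetone/H2O, 50 °C
Reagents that add atoms: water, O
Why: mild acid hydrolysis of the dioxolane; the TBS ethers, acetates and allylic chloride should survive.

Step 22
Reactants: 28 ketone
Product: 29 11(20)-methylene compound
Conditions: Cp2TiMe2, toluene, 65 °C
Reagents that add atoms: dimethyltitanocene, C[Ti](C)(C1C=CC=C1)C1C=CC=C1
Why: non-basic Petasis methylenation avoids epimerisation at C10 and β-elimination of the C9 acetate; the ketone reacts before the esters.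

Step 23
Reactants: 29 diene
Product: 30 11R spiro-epoxide, 2,3-bis(TBS) ether
Conditions: mCPBA, NaHCO3, CH2Cl2, 0 °C
Reagents that add atoms: 3-chloroperbenzoic acid, OOC(=O)c1cccc(Cl)c1
Why: Prilezhaev epoxidation of the electron-richer C11=C20 alkene (C5=C16 is deactivated by allylic Cl and O), from the face opposite the axial C15 methyl and the C9 substituent, so the oxygen ends α.

Step 24
Reactants: 30 bis(silyl ether)
Product: 31 CNP0340728.1 (target)
Conditions: HF·pyridine, pyridine, THF, 0 °C → rt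
Reagents that add atoms: none
Why: buffered fluoride desilylation frees the 2,3-diol without acyl migration and should spare the epoxide and the allylic chloride.

**Compound list**

1 | but-2-yn-1-ol | CC#CCO | starting material
2 | (Z)-3-iodobut-2-en-1-ol | I/C(C)=C\CO | intermediate
3 | (Z)-3-iodobut-2-enal | I/C(C)=C\C=O | intermediate
4 | ethyl diazoacetate | CCOC(=O)C=[N+]=[N-] | starting material
5 | ethyl (3S,4Z)-2-diazo-3-hydroxy-5-iodohex-4-enoate | I/C(C)=C\[C@H](O)C(=[N+]=[N-])C(=O)OCC | intermediate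
6 | 2-bromopropanoyl bromide (racemic) | CC(Br)C(Br)=O | starting material
7 | ethyl (3S,4Z)-3-[(2-bromopropanoyl)oxy]-2-diazo-5-iodohex-4-enoate, epimers at CHBr | I/C(C)=C\[C@H](OC(=O)C(C)Br)C(=[N+]=[N-])C(=O)OCC | intermediate
8 | ethyl (3S,4Z)-3-[(2-bromopropanoyl)oxy]-5-iodo-2-oxohex-4-enoate, epimers at CHBr | I/C(C)=C\[C@H](OC(=O)C(C)Br)C(=O)C(=O)OCC | intermediate
9 | ethyl (2S,3S,4R)-3-hydroxy-2-[(Z)-2-iodoprop-1-en-1-yl]-4-methyl-5-oxooxolane-3-carboxylate (OH cis to alkenyl and methyl) | I/C(C)=C\[C@@H]1OC(=O)[C@H](C)[C@@]1(O)C(=O)OCC | intermediate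
10 | (3R,4R,5S)-4-hydroxy-4-(hydroxymethyl)-5-[(Z)-2-iodoprop-1-en-1-yl]-3-methyloxolan-2-one | I/C(C)=C\[C@@H]1OC(=O)[C@H](C)[C@@]1(O)CO | intermediate
11 | (2S,3S,4R)-3-hydroxy-2-[(Z)-2-iodoprop-1-en-1-yl]-4-methyl-5-oxooxolane-3-carbaldehyde | I/C(C)=C\[C@@H]1OC(=O)[C@H](C)[C@@]1(O)C=O | intermediate
12 | 1,4-dioxaspiro[4.5]dec-6-en-8-one | O=C1C=CC2(CC1)OCCO2 | starting material
13 | 7-(hydroxymethyl)-1,4-dioxaspiro[4.5]dec-6-en-8-one | O=C1C(CO)=CC2(CC1)OCCO2 | intermediate
14 | 7-(bromomethyl)-1,4-dioxaspiro[4.5]dec-6-en-8-one | O=C1C(CBr)=CC2(CC1)OCCO2 | intermediate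
15 | allylation adduct: lactone with C8–OH and (9S)-C9–OH bonded to (10S)-C10 of the 1-methylene-14-oxo-11,11-ethylenedioxycyclohexane; Z vinyl iodide | I/C(C)=C\[C@@H]1OC(=O)[C@H](C)[C@@]1(O)[C@@H](O)[C@@H]1C(=C)C(=O)CCC12OCCO2 | intermediate
16 | C9 acetate of 15 | I/C(C)=C\[C@@H]1OC(=O)[C@H](C)[C@@]1(O)[C@@H](OC(C)=O)[C@@H]1C(=C)C(=O)CCC12OCCO2 | intermediate
17 | (E)-3-(tributylstannyl)prop-2-en-1-ol | CCCC[Sn](CCCC)(CCCC)/C=C/CO | starting material
18 | (2E,4Z)-dienol (C2 primary alcohol, C3=C4 E, C5=C6 Z) | OC/C=C/C(C)=C\[C@@H]1OC(=O)[C@H](C)[C@@]1(O)[C@@H](OC(C)=O)[C@@H]1C(=C)C(=O)CCC12OCCO2 | intermediate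
19 | (3S,4S)-trans-3,4-epoxy alcohol | OC[C@@H]1O[C@H]1/C(C)=C\[C@@H]2OC(=O)[C@H](C)[C@@]2(O)[C@@H](OC(C)=O)[C@@H]2C(=C)C(=O)CCC23OCCO3 | intermediate
20 | trans-3,4-epoxy aldehyde (C2 CHO), seco precursor | O=C[C@@H]1O[C@H]1/C(C)=C\[C@@H]2OC(=O)[C@H](C)[C@@]2(O)[C@@H](OC(C)=O)[C@@H]2C(=C)C(=O)CCC23OCCO3 | intermediate
21 | indium(III) enolate C14(OIn(OAc)2)=C1(CH3) of 20 | O=C[C@@H]1O[C@H]1/C(C)=C\[C@@H]2OC(=O)[C@H](C)[C@@]2(O)[C@@H](OC(C)=O)[C@@H]2C(C)=C(O[In](OC(C)=O)OC(C)=O)CCC23OCCO3 | intermediate
22 | ten-membered aldol (1S,2R; 3,4-epoxide intact; C8–OH free), the indium aldolate drawn as its C2 alcohol | C/C1=C/[C@@H]2OC(=O)[C@H](C)[C@@]2(O)[C@@H](OC(C)=O)[C@H]2C3(OCCO3)CCC(=O)[C@]2(C)[C@@H](O)[C@@H]2O[C@@H]12 | intermediate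
23 | bridged core: 4,8-ether, 2,3-diol, 14-ketone, 9-acetate, Δ5 olefin, C11 ketal | CC1[C@H]2O[C@]3([C@@H](C)C(=O)O[C@H]3C=1)[C@@H](OC(C)=O)[C@H]1C4(OCCO4)CCC(=O)[C@]1(C)[C@@H](O)[C@@H]2O | intermediate
24 | 2,3-bis(TBS) ether of 23 | CC1[C@H]2O[C@]3([C@@H](C)C(=O)O[C@H]3C=1)[C@@H](OC(C)=O)[C@H]1C4(OCCO4)CCC(=O)[C@]1(C)[C@@H](O[Si](C)(C)C(C)(C)C)[C@@H]2O[Si](C)(C)C(C)(C)C | intermediate
25 | (14S)-14α-alcohol | CC1[C@H]2O[C@]3([C@@H](C)C(=O)O[C@H]3C=1)[C@@H](OC(C)=O)[C@H]1C4(OCCO4)CC[C@H](O)[C@]1(C)[C@@H](O[Si](C)(C)C(C)(C)C)[C@@H]2O[Si](C)(C)C(C)(C)C | intermediate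
26 | 9,14-diacetate, Δ5 olefin | CC1[C@H]2O[C@]3([C@@H](C)C(=O)O[C@H]3C=1)[C@@H](OC(C)=O)[C@H]1C4(OCCO4)CC[C@H](OC(C)=O)[C@]1(C)[C@@H](O[Si](C)(C)C(C)(C)C)[C@@H]2O[Si](C)(C)C(C)(C)C | intermediate
27 | (6S)-6-chloro-5(16)-ene, C11 ketal | C=C1[C@H]2O[C@]3([C@@H](C)C(=O)O[C@H]3[C@H]1Cl)[C@@H](OC(C)=O)[C@H]1C4(OCCO4)CC[C@H](OC(C)=O)[C@]1(C)[C@@H](O[Si](C)(C)C(C)(C)C)[C@@H]2O[Si](C)(C)C(C)(C)C | intermediate
28 | C11 ketone | C=C1[C@H]2O[C@]3([C@@H](C)C(=O)O[C@H]3[C@H]1Cl)[C@@H](OC(C)=O)[C@H]1C(=O)CC[C@H](OC(C)=O)[C@]1(C)[C@@H](O[Si](C)(C)C(C)(C)C)[C@@H]2O[Si](C)(C)C(C)(C)C | intermediate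
29 | 11(20)-methylene compound | C=C1[C@H]2O[C@]3([C@@H](C)C(=O)O[C@H]3[C@H]1Cl)[C@@H](OC(C)=O)[C@H]1C(=C)CC[C@H](OC(C)=O)[C@]1(C)[C@@H](O[Si](C)(C)C(C)(C)C)[C@@H]2O[Si](C)(C)C(C)(C)C | intermediate
30 | (11R)-11,20-epoxide, 2,3-bis(TBS) ether | C=C1[C@H]2O[C@]3([C@@H](C)C(=O)O[C@H]3[C@H]1Cl)[C@@H](OC(C)=O)[C@H]1[C@]3(CC[C@H](OC(C)=O)[C@]1(C)[C@@H](O[Si](C)(C)C(C)(C)C)[C@@H]2O[Si](C)(C)C(C)(C)C)CO3 | intermediate
31 | CNP0340728.1 | C=C1[C@H]2O[C@]3([C@@H](C)C(=O)O[C@H]3[C@H]1Cl)[C@@H](OC(C)=O)[C@H]1[C@]3(CC[C@H](OC(C)=O)[C@]1(C)[C@@H](O)[C@@H]2O)CO3 | target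

**Totals**

Total step count: 24. Longest linear sequence: 22 (steps 1–8 and 11–24; steps 9–10 make the second fragment).

**Steps most likely to fail**

Step 16. The indium enolate may be protonated, or the aldehyde reduced, before the ten-membered ring closes; oligomerisation may outrun the medium-ring aldol; and early epoxide opening would leave an eight-membered closure with the wrong ring fusion. The fallback uses known reaction types, sets out from 19 and rejoins at 23. Rh-catalysed 1,4-hydrosilylation of the enone with excess Et3SiH, which also silylates the primary hydroxyl, should give the bis(triethylsilyl) compound F1. NBS bromination of its silyl enol ether should give the tertiary α-bromo ketone F2 (C1 epimers). Swern conditions, which oxidise primary triethylsilyl ethers directly, should give the bromo keto aldehyde F3. A SmI2-mediated intramolecular Reformatsky-type aldol (THF, −78 °C, high dilution) should then give the ten-membered aldol 22, and a separate CSA-catalysed transannular 6-exo opening of the vinyl epoxide should give 23.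

Step 11. The allylindium may react through its CH2 terminus because the ring carbon lies next to the ketal; facial discrimination at the α-hydroxy aldehyde may be weak; and the lactone may migrate to the new C9 hydroxyl. The fallback sets out from 14 and rejoins at 15. Copper-catalysed borylation (B2pin2, CuCl, KOtBu) should give the allylboronate F4. Allylboration of 11 (toluene, 40 °C, or Sc(OTf)3 cat.) runs through a closed six-membered transition state in which γ-attack is obligatory and the C8 hydroxyl can bind boron, and should give 15.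

Step 20. Chlorine may be delivered from the wrong face, may add across the olefin, or the proton may be lost from C4 instead of C16. The fallback sets out from 26 and rejoins at 27. A Schenck ene reaction with singlet oxygen (TPP, O2, hν) and PPh3 reduction should give the 6α allylic alcohol F5. Dess–Martin oxidation should give the enone F6, and Luche reduction from the open α face the 6β alcohol F7. Chlorination with inversion (MsCl, LiCl, collidine, DMF) should give 27.

**Further compounds**

F1 | step 16 | bis(triethylsilyl) compound: C2–OTES epoxy alcohol with C14(OTES)=C1(CH3) enol ether | CC[Si](CC)(CC)OC[C@@H]1O[C@H]1/C(C)=C\[C@@H]2OC(=O)[C@H](C)[C@@]2(O)[C@@H](OC(C)=O)[C@@H]2C(C)=C(O[Si](CC)(CC)CC)CCC23OCCO3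
F2 | step 16 | 1-bromo-1-methyl-14-ketone, C2–OTES (C1 epimers) | CC[Si](CC)(CC)OC[C@@H]1O[C@H]1/C(C)=C\[C@@H]2OC(=O)[C@H](C)[C@@]2(O)[C@@H](OC(C)=O)[C@@H]2C(C)(Br)C(=O)CCC23OCCO3
F3 | step 16 | bromo keto epoxy aldehyde (C1 epimers) | O=C[C@@H]1O[C@H]1/C(C)=C\[C@@H]2OC(=O)[C@H](C)[C@@]2(O)[C@@H](OC(C)=O)[C@@H]2C(C)(Br)C(=O)CCC23OCCO3
F4 | step 11 | 7-[(4,4,5,5-tetramethyl-1,3,2-dioxaborolan-2-yl)methyl]-1,4-dioxaspiro[4.5]dec-6-en-8-one | O=C1C(CB3OC(C)(C)C(C)(C)O3)=CC2(CC1)OCCO2
F5 | step 20 | 6α-hydroxy-5(16)-ene | C=C1[C@H]2O[C@]3([C@@H](C)C(=O)O[C@H]3[C@H]1O)[C@@H](OC(C)=O)[C@H]1C4(OCCO4)CC[C@H](OC(C)=O)[C@]1(C)[C@@H](O[Si](C)(C)C(C)(C)C)[C@@H]2O[Si](C)(C)C(C)(C)C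
F6 | step 20 | 6-oxo-5(16)-ene | C=C1[C@H]2O[C@]3([C@@H](C)C(=O)O[C@H]3C1=O)[C@@H](OC(C)=O)[C@H]1C4(OCCO4)CC[C@H](OC(C)=O)[C@]1(C)[C@@H](O[Si](C)(C)C(C)(C)C)[C@@H]2O[Si](C)(C)C(C)(C)C
F7 | step 20 | 6β-hydroxy-5(16)-ene | C=C1[C@H]2O[C@]3([C@@H](C)C(=O)O[C@H]3[C@@H]1O)[C@@H](OC(C)=O)[C@H]1C4(OCCO4)CC[C@H](OC(C)=O)[C@]1(C)[C@@H](O[Si](C)(C)C(C)(C)C)[C@@H]2O[Si](C)(C)C(C)(C)C
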